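**Plan**
- Retrosynthetic cuts, in order: the protecting groups; the aryl ester C7–O–C(=O)Ar; the pyran bond O2–C3 together with the C4a=C5 unsaturation; the carbocycle bond C6–C7; the acyl bond C8a–C8; the bonds O2–C6 and C4a–C5 of a temporary acetal ring; the enyne C(sp)–C(sp2) bond of the side chain.
- Enabling feature: the carbocycle holds an α-ketol, C6(=O)–C7(O)(CH3), whose second flank C8(=O) belongs to a vinylogous ester (O2–C1=C8a–C8=O). C6–C7 is therefore a crossed-benzoin retron in which only the C7 carbonyl is a free ketone.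
- Forward order: side chain first; then a temporary dihydropyran in which O2 bridges C1 and C6 (hetero-Diels–Alder); C8/C7 added by acylation; the acetal opened to free the C6 aldehyde; carbocycle closed at C6–C7; C4a–C5 dehydrogenated; pyran ring closed at O2–C3; esterification; deprotection.
- Stereochemistry: C7 (R) is set by a chiral triazolium carbene in the ring closure. The E alkene comes from the E vinyl iodide and is never touched. C4a and the acetal carbon are temporary centres that are erased.

Key step: step 8

Remark: locants are those of the isochromene core of the target (O2, C1, C3, C4, C4a, C5, C6, C7, C8, C8a).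
Remark (assumption): the (5aS,10bR) antipode of the triazolium salt is taken to give the (R) carbinol at C7; if the sense proves opposite, the mirror-image salt is used in the same way.

**Route**

Step 1
Reactants: 1 (E)-3-iodoacrylic acid
Product: 2 tert-butyl (E)-3-iodoacrylate
Conditions: tert-butyl 2,2,2-trichloroacetimidate (2 equiv), BF3·OEt2 (cat.), CH2Cl2–cyclohexane, 23 °C
Reagents that add atoms: tert-butyl 2,2,2-trichloroacetimidate, CC(C)(C)OC(=N)C(Cl)(Cl)Cl
Why: Acid-catalysed O-alkylation of the acid by the imidate (tert-butyl transfer) should give the ester without touching the vinyl iodide or its E geometry.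

Step 2
Reactants: 2 tert-butyl (E)-3-iodoacrylate; 3 (E)-pent-2-en-4-yn-1-ol
Product: 4 tert-butyl (2E,6E)-8-hydroxyocta-2,6-dien-4-ynoate
Conditions: Pd(PPh3)2Cl2 (2 mol %), CuI (4 mol %), Et3N, THF, 23 °C
Reagents that add atoms: none
Why: Sonogashira coupling of a vinyl iodide with a terminal alkyne proceeds with retention of both E double bonds and tolerates the free allylic alcohol.

Step 3
Reactants: 4 tert-butyl (2E,6E)-8-hydroxyocta-2,6-dien-4-ynoate
Product: 5 tert-butyl (2E,6E)-8-oxoocta-2,6-dien-4-ynoate
Conditions: MnO2 (activated, excess), CH2Cl2, 23 °C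
Reagents that add atoms: none
Why: Allylic oxidation with MnO2 stops at the enal and should leave the enoate, the alkyne and both E geometries intact.

Step 4
Reactants: 5 tert-butyl (2E,6E)-8-oxoocta-2,6-dien-4-ynoate; 6 ethyl vinyl ether
Product: 7 tert-butyl (2E)-5-(2-ethoxy-3,4-dihydro-2H-pyran-4-yl)pent-2-en-4-ynoate
Conditions: 6 (10 equiv), Yb(fod)3 [ytterbium tris(6,6,7,7,8,8,8-heptafluoro-2,2-dimethyloctane-3,5-dionate)] (5 mol %), CH2Cl2, 23 °C
Reagents that add atoms: none
Why: The Lewis-acid-catalysed inverse-electron-demand hetero-Diels–Alder reaction of the enal (as 1-oxadiene) with the vinyl ether should join O2 to the ethoxy-bearing carbon (future C6) and C4a to C5, giving a racemic cis/trans acetal whose two stereocentres are both erased later.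

Step 5
Reactants: 8 pyruvic acid
Product: 9 pyruvoyl chloride
Conditions: Cl2CHOCH3 (1.05 equiv), neat, 50 °C, then distillation
Reagents that add atoms: dichloromethyl methyl ether, COC(Cl)Cl
Why: Dichloromethyl methyl ether converts α-keto acids into their acid chlorides under neutral conditions without the decarbonylation that harsher chlorinating agents cause.

Step 6
Reactants: 7 tert-butyl (2E)-5-(2-ethoxy-3,4-dihydro-2H-pyran-4-yl)pent-2-en-4-ynoate; 9 pyruvoyl chloride
Product: 10 tert-butyl (2E)-5-[2-ethoxy-5-(2-oxopropanoyl)-3,4-dihydro-2H-pyran-4-yl]pent-2-en-4-ynoate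
Conditions: 9 (1.5 equiv), pyridine (2 equiv), CH2Cl2, −20 to 23 °C
Reagents that add atoms: none
Why: Electrophilic C-acylation of the enol ether at its β-carbon C8a (Friedel–Crafts-type acylation–elimination, as known for trichloroacetyl and oxalyl chlorides with 2-alkoxy-dihydropyrans) should install the C8–C7 diketone as a vinylogous ester, pyridine trapping HCl so that the acetal survives.

Step 7
Reactants: 10 tert-butyl (2E)-5-[2-ethoxy-5-(2-oxopropanoyl)-3,4-dihydro-2H-pyran-4-yl]pent-2-en-4-ynoate
Product: 11 tert-butyl (2E)-5-[2-hydroxy-5-(2-oxopropanoyl)-3,4-dihydro-2H-pyran-4-yl]pent-2-en-4-ynoate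
Conditions: 1 M aqueous HCl, THF, 23 °C
Reagents that add atoms: water, O
Why: Mild aqueous acid hydrolyses the ethyl acetal to the lactol (acetal hydrolysis), while the vinylogous ester, the diketone and the tert-butyl ester should survive at this acid strength.

Step 8
Reactants: 11 tert-butyl (2E)-5-[2-hydroxy-5-(2-oxopropanoyl)-3,4-dihydro-2H-pyran-4-yl]pent-2-en-4-ynoate
Product: 13 tert-butyl (2E)-5-[(4R)-4-hydroxy-2-(hydroxymethylidene)-4-methyl-3,5-dioxocyclohexyl]pent-2-en-4-ynoate, via open-chain keto-aldehyde 12 (not isolated)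
Conditions: (5aS,10bR)-2-(pentafluorophenyl)-5a,10b-dihydro-4H,6H-indeno[2,1-b][1,2,4]triazolo[4,3-d][1,4]oxazin-2-ium tetrafluoroborate (15 mol %), NaOAc (30 mol %), CHCl3, 23 °C, argon
Reagents that add atoms: none
Why: Lactol 11 is in ring–chain equilibrium with keto-aldehyde 12; the triazolylidene carbene adds to the C6 aldehyde, proton transfer gives the Breslow enaminol (a C6 acyl-anion equivalent), this attacks the C7 methyl-ketone carbonyl, and collapse of the adduct releases the carbene and α-ketol 13. The closest known reaction type is the carbene-catalysed enantioselective intramolecular crossed aldehyde–ketone benzoin reaction, including its use on δ-keto aldehydes that carry an acidic 1,3-dicarbonyl unit and rest as lactols. The carbocycle (C5–C6–C7–C8–C8a–C4a) closes in a 6-exo-trig mode. The new C7 centre is set by the catalyst: the fused aminoindane wall shields one face of the enaminol, and the ketone docks through a hydrogen bond from the enaminol O–H with its small methyl group toward the N-aryl group, so that one face of C7 is attacked. The step needs C7 to be chosen over the C8 and C1 carbonyls and over aldol chemistry at C5; C8 and C1 are tied up as a hydrogen-bonded hydroxymethylene ketone (a vinylogous acid), C7 is the free, activated half of a 1,2-diketone, and the weak acetate base keeps enolate concentrations low. The racemic C4a centre carries only a slim, rod-like alkynyl group, so both antipodes should follow the catalyst, and C4a is erased in step 9.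

Step 9
Reactants: 13 tert-butyl (2E)-5-[(4R)-4-hydroxy-2-(hydroxymethylidene)-4-methyl-3,5-dioxocyclohexyl]pent-2-en-4-ynoate
Product: 15 tert-butyl (2E)-3-[(7R)-7-hydroxy-7-methyl-6,8-dioxo-7,8-dihydro-6H-isochromen-3-yl]prop-2-enoate, via alkynyl hydroxymethylene dienone 14 (not isolated)
Conditions: DDQ (2,3-dichloro-5,6-dicyano-1,4-benzoquinone, 1.2 equiv), 1,4-dioxane, 23 to 50 °C; then aqueous KH2PO4/K2HPO4 buffer (pH 7), MeCN, 23 °C
Reagents that add atoms: none
Why: DDQ should abstract hydride from the doubly activated C4a–H (allylic to the enol and propargylic) and loss of the C5 proton gives dienone 14 (DDQ dehydrogenation), whose enol oxygen O2 then adds to alkyne carbon C3 in a 6-endo-dig oxa-Michael (1,6-addition) cycloisomerisation of the kind known for such alkynyl hydroxymethylene dienones, with C7 untouched.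

Step 10
Reactants: 16 2,4-dihydroxy-6-methylbenzoic acid (orsellinic acid)
Product: 17 methoxymethyl 2,4-bis(methoxymethoxy)-6-methylbenzoate
Conditions: CH3OCH2Cl (3.6 equiv), iPr2NEt (4 equiv), CH2Cl2, 0 to 40 °C
Reagents that add atoms: chloromethyl methyl ether, COCCl
Why: O-Alkylation with chloromethyl methyl ether under amine base (Williamson-type) protects both phenols and, as the methoxymethyl ester, the acid.

Step 11
Reactants: 17 methoxymethyl 2,4-bis(methoxymethoxy)-6-methylbenzoate
Product: 18 2,4-bis(methoxymethoxy)-6-methylbenzoic acid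
Conditions: LiOH·H2O, THF–MeOH–H2O, 23 °C; then 1 M HCl to pH 4 at 0 °C
Reagents that add atoms: lithium hydroxide, [Li+].[OH-]
Why: Saponification cleaves the reactive methoxymethyl ester at the acyl–oxygen bond, while the aryl methoxymethyl ethers are stable to base.

Step 12
Reactants: 15 tert-butyl (2E)-3-[(7R)-7-hydroxy-7-methyl-6,8-dioxo-7,8-dihydro-6H-isochromen-3-yl]prop-2-enoate; 18 2,4-bis(methoxymethoxy)-6-methylbenzoic acid
Product: 20 tert-butyl (2E)-3-[(7R)-7-{[2,4-bis(methoxymethoxy)-6-methylbenzoyl]oxy}-7-methyl-6,8-dioxo-7,8-dihydro-6H-isochromen-3-yl]prop-2-enoate, via aroyl chloride 19 (not isolated)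
Conditions: 18, 1-chloro-N,N,2-trimethylprop-1-en-1-amine, CH2Cl2, 0 °C; then 15, Et3N, 4-(dimethylamino)pyridine, CH2Cl2, 23 to 40 °C
Reagents that add atoms: none
Why: Neutral chlorination of 18 with the α-chloroenamine gives acid chloride 19, whose acylpyridinium form acylates the tertiary C7 hydroxyl, the only hydroxyl in 15 (nucleophilic-catalysis esterification), and the C7 configuration is kept because no bond to C7 is broken.

Step 13
Reactants: 20 tert-butyl (2E)-3-[(7R)-7-{[2,4-bis(methoxymethoxy)-6-methylbenzoyl]oxy}-7-methyl-6,8-dioxo-7,8-dihydro-6H-isochromen-3-yl]prop-2-enoate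
Product: 21 mitorubrinic acid
Conditions: CF3CO2H–CH2Cl2 (1:3), 0 to 23 °C; aqueous work-up
Reagents that add atoms: none
Why: Trifluoroacetic acid removes the tert-butyl ester (loss of 2-methylpropene) and both aryl methoxymethyl ethers (acetal cleavage) in one operation, while the acid-stable pyranoquinone core and the tertiary aryl ester, whose C7 cation would be destabilised by two flanking carbonyls, should survive.

**Compound list**

1 | (E)-3-iodoacrylic acid | OC(=O)/C=C/I | starting material
2 | tert-butyl (E)-3-iodoacrylate | CC(C)(C)OC(=O)/C=C/I | intermediate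
3 | (E)-pent-2-en-4-yn-1-ol | OC/C=C/C#C | starting material
4 | tert-butyl (2E,6E)-8-hydroxyocta-2,6-dien-4-ynoate | CC(C)(C)OC(=O)/C=C/C#C/C=C/CO | intermediate
5 | tert-butyl (2E,6E)-8-oxoocta-2,6-dien-4-ynoate | CC(C)(C)OC(=O)/C=C/C#C/C=C/C=O | intermediate
6 | ethyl vinyl ether | C=COCC | starting material
7 | tert-butyl (2E)-5-(2-ethoxy-3,4-dihydro-2H-pyran-4-yl)pent-2-en-4-ynoate (racemic, cis/trans mixture at the acetal carbon) | CCOC1CC(C#C/C=C/C(=O)OC(C)(C)C)C=CO1 | intermediate
8 | pyruvic acid | CC(=O)C(=O)O | starting material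
9 | pyruvoyl chloride | CC(=O)C(=O)Cl | intermediate
10 | tert-butyl (2E)-5-[2-ethoxy-5-(2-oxopropanoyl)-3,4-dihydro-2H-pyran-4-yl]pent-2-en-4-ynoate (racemic, cis/trans mixture) | CCOC1CC(C#C/C=C/C(=O)OC(C)(C)C)C(C(=O)C(C)=O)=CO1 | intermediate
11 | tert-butyl (2E)-5-[2-hydroxy-5-(2-oxopropanoyl)-3,4-dihydro-2H-pyran-4-yl]pent-2-en-4-ynoate (racemic at C4 of the pyran, anomer mixture) | OC1CC(C#C/C=C/C(=O)OC(C)(C)C)C(C(=O)C(C)=O)=CO1 | intermediate
12 | tert-butyl (2E)-7-(hydroxymethylidene)-8,9-dioxo-6-(2-oxoethyl)dec-2-en-4-ynoate (open-chain tautomer of 11) | O=CCC(C#C/C=C/C(=O)OC(C)(C)C)C(=CO)C(=O)C(C)=O | intermediate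
13 | tert-butyl (2E)-5-[(4R)-4-hydroxy-2-(hydroxymethylidene)-4-methyl-3,5-dioxocyclohexyl]pent-2-en-4-ynoate (both epimers at ring C1, the future C4a) | O[C@]1(C)C(=O)CC(C#C/C=C/C(=O)OC(C)(C)C)C(=CO)C1=O | intermediate
14 | tert-butyl (2E)-5-[(4R)-4-hydroxy-6-(hydroxymethylidene)-4-methyl-3,5-dioxocyclohex-1-en-1-yl]pent-2-en-4-ynoate | O[C@]1(C)C(=O)C=C(C#C/C=C/C(=O)OC(C)(C)C)C(=CO)C1=O | intermediate
15 | tert-butyl (2E)-3-[(7R)-7-hydroxy-7-methyl-6,8-dioxo-7,8-dihydro-6H-isochromen-3-yl]prop-2-enoate | O[C@]1(C)C(=O)C=C2C=C(/C=C/C(=O)OC(C)(C)C)OC=C2C1=O | intermediate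
16 | 2,4-dihydroxy-6-methylbenzoic acid (orsellinic acid) | Cc1cc(O)cc(O)c1C(=O)O | starting material
17 | methoxymethyl 2,4-bis(methoxymethoxy)-6-methylbenzoate | COCOC(=O)c1c(C)cc(OCOC)cc1OCOC | intermediate
18 | 2,4-bis(methoxymethoxy)-6-methylbenzoic acid | Cc1cc(OCOC)cc(OCOC)c1C(=O)O | intermediate
19 | 2,4-bis(methoxymethoxy)-6-methylbenzoyl chloride | Cc1cc(OCOC)cc(OCOC)c1C(=O)Cl | intermediate
20 | tert-butyl (2E)-3-[(7R)-7-{[2,4-bis(methoxymethoxy)-6-methylbenzoyl]oxy}-7-methyl-6,8-dioxo-7,8-dihydro-6H-isochromen-3-yl]prop-2-enoate | Cc1cc(OCOC)cc(OCOC)c1C(=O)O[C@]1(C)C(=O)C=C2C=C(/C=C/C(=O)OC(C)(C)C)OC=C2C1=O | intermediate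
21 | mitorubrinic acid, (2E)-3-[(7R)-7-[(2,4-dihydroxy-6-methylbenzoyl)oxy]-7-methyl-6,8-dioxo-7,8-dihydro-6H-isochromen-3-yl]prop-2-enoic acid | Cc1cc(O)cc(O)c1C(=O)O[C@]1(C)C(=O)C=C2C=C(/C=C/C(=O)O)OC=C2C1=O | target

**Step count and risks**

Total step count: 13. Longest linear sequence: 10 steps (steps 1, 2, 3, 4, 6, 7, 8, 9, 12, 13).

Steps most likely to fail:

Step 8. What may go wrong: for one antipode of the racemic C4a centre the substrate may override the catalyst (a mismatched pairing), so that facial selectivity at C7 erodes. Fallback: fix C4a first and let it reinforce the closure. The fallback sets out from 5 (with 6). The hetero-Diels–Alder reaction is run with the tridentate Schiff-base chromium chloride complex CrCl(L) [L = dianion of (1S,2R)-1-{[3-(adamantan-1-yl)-2-hydroxy-5-methylbenzylidene]amino}indan-2-ol] and 4 Å molecular sieves, a known enantioselective version for enals and ethyl vinyl ether, to give the enantio-enriched cis acetal F1. Acylation with 9 as in step 6 gives the diketone F2, and hydrolysis as in step 7 gives the C4-defined lactol F3. The benzoin closure is then run with the triazolium antipode that is matched with C4a (the chromium antipode being chosen accordingly; the pairing drawn is one of the two possible) to give the single-diastereomer ketol F4. DDQ and buffer as in step 9 bring the material back to the route at 15.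

Step 9. What may go wrong: hydride abstraction at C4a may be slower than attack of DDQ on the electron-rich hydroxymethylene enol, so that the enol is consumed before dehydrogenation. Fallback: a Saegusa–Ito dehydrogenation. It sets out from 13. Me3SiOTf and Et3N in CH2Cl2 silylate both hydroxyls and turn the C6 ketone, which can enolise only toward C5, into its silyl enol ether, giving the tris(trimethylsilyl) compound F5. Pd(OAc)2 in MeCN dehydrosilylates it to the bis(trimethylsilyl) dienone F6. Buffered aqueous work-up (KH2PO4/K2HPO4, then KF) removes the silyl groups to give 14, which cyclises as in step 9, so the route is rejoined at 15.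

Step 12. What may go wrong: acyl transfer to the hindered tertiary α-ketol hydroxyl may be so slow that the ortho-alkoxy acid chloride decays (loss of chloromethyl methyl ether to a benzodioxinone) before esterification. Fallback: switch from nucleophilic catalysis to an acylium-type acylation, which suits both a 2,6-disubstituted benzoic acid and the acid-stable core. It sets out from 18. Trifluoroacetic anhydride in CH2Cl2 at 0 °C gives the mixed trifluoroacetic anhydride F7, which ionises toward the hindered aroyl cation and acylates 15 without base, returning to the route at 20. Any methoxymethyl group lost on the way is of no consequence, since step 13 removes both.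

Further compounds
F1 | step 8 | tert-butyl (2E)-5-[(2S,4S)-2-ethoxy-3,4-dihydro-2H-pyran-4-yl]pent-2-en-4-ynoate | CCO[C@@H]1C[C@H](C#C/C=C/C(=O)OC(C)(C)C)C=CO1
F2 | step 8 | tert-butyl (2E)-5-[(2S,4R)-2-ethoxy-5-(2-oxopropanoyl)-3,4-dihydro-2H-pyran-4-yl]pent-2-en-4-ynoate | CCO[C@@H]1C[C@H](C#C/C=C/C(=O)OC(C)(C)C)C(C(=O)C(C)=O)=CO1
F3 | step 8 | tert-butyl (2E)-5-[(4R)-2-hydroxy-5-(2-oxopropanoyl)-3,4-dihydro-2H-pyran-4-yl]pent-2-en-4-ynoate | OC1C[C@H](C#C/C=C/C(=O)OC(C)(C)C)C(C(=O)C(C)=O)=CO1
F4 | step 8 | tert-butyl (2E)-5-[(1R,4R)-4-hydroxy-2-(hydroxymethylidene)-4-methyl-3,5-dioxocyclohexyl]pent-2-en-4-ynoate | O[C@]1(C)C(=O)C[C@H](C#C/C=C/C(=O)OC(C)(C)C)C(=CO)C1=O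
F5 | step 9 | tert-butyl (2E)-5-[(4R)-4-methyl-3-oxo-4,5-bis(trimethylsilyloxy)-2-[(trimethylsilyloxy)methylidene]cyclohex-5-en-1-yl]pent-2-en-4-ynoate | C[Si](C)(C)O[C@]1(C)C(O[Si](C)(C)C)=CC(C#C/C=C/C(=O)OC(C)(C)C)C(=CO[Si](C)(C)C)C1=O
F6 | step 9 | tert-butyl (2E)-5-[(4R)-4-methyl-3,5-dioxo-4-(trimethylsilyloxy)-6-[(trimethylsilyloxy)methylidene]cyclohex-1-en-1-yl]pent-2-en-4-ynoate | C[Si](C)(C)O[C@]1(C)C(=O)C=C(C#C/C=C/C(=O)OC(C)(C)C)C(=CO[Si](C)(C)C)C1=O
F7 | step 12 | 2,4-bis(methoxymethoxy)-6-methylbenzoic trifluoroacetic anhydride | Cc1cc(OCOC)cc(OCOC)c1C(=O)OC(=O)C(F)(F)F
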